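## Plan

- The target is (13R)-6α-angeloyloxylabd-14-ene-8α,13-diol (5S,6S,8R,9R,10S,13R; labdane numbering). The retrosynthesis cuts the C6 ester C–O bond, then C9–C10 together with C8–OH (ring B), then C6–C7.
- This leaves β-cyclocitral (ring A: C1–C5, C10, C18–C20, with its aldehyde carbon as C6) and (R)-linalool (C7–C9 and C11–C17, its carbinol carbon as C13).
- The enabling feature: in ring A the C5=C10 double bond carries the oxygenated C6, so C6–C5–C10 can become an allyl cation. The C8=C9 double bond of the linalool half is placed so that C9 reaches C10 and closes the six-membered ring B.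
- Forward: 1 is silylated, hydroxylated at its E-methyl group and chlorinated; its allylbarium reagent adds to 6 (C6–C7 bond); acid closes ring B (ring A is bought); the Δ5 bond is epoxidised and opened reductively to the 6α-alcohol; angeloylation and desilylation finish the synthesis.
- Stereochemistry: C13 from (R)-linalool; C8, C9 and C10 from the E-alkene, a chair-like closure and anti capture by water, with the face of C10 chosen by a chiral counteranion; C6 from α-face epoxidation; C5 from α-face hydrogen-atom transfer; the Z-ester from angelic acid.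

Key step: step 5

Remark 1: labdane numbering and α/β descriptors are used from compound 8 on (α is the face opposite the C10 methyl group, C20).
Remark 2: the sense of induction of the chiral acid in step 5 cannot be predicted; the (S,S)-acid is written, and its mirror image would be used should it pair with the wrong face of C10.

## Route

Step 1
Reactants: 1 (R)-linalool
Product: 2 (R)-linalool tert-butyldimethylsilyl ether
Conditions: TBSOTf, 2,6-lutidine, CH2Cl2, 0 °C to rt
Reagents that add atoms: tert-butyldimethylsilyl triflate, CC(C)(C)[Si](C)(C)OS(=O)(=O)C(F)(F)F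
Why: Silyl triflate/lutidine silylation is the standard protection of a hindered tertiary alcohol and should leave the C13 stereocentre and both alkenes untouched.

Step 2
Reactants: 2 (R)-linalool tert-butyldimethylsilyl ether
Product: 3 (2E,6R)-6-(tert-butyldimethylsilyloxy)-2,6-dimethylocta-2,7-dien-1-ol
Conditions: SeO2 (0.3 equiv), t-BuOOH (3 equiv), salicylic acid (0.1 equiv), CH2Cl2, 0 °C to rt, stopped before over-oxidation
Reagents that add atoms: selenium dioxide, O=[Se]=O (oxygen carrier); tert-butyl hydroperoxide, CC(C)(C)OO (terminal oxidant)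
Why: The Sharpless SeO2/t-BuOOH allylic oxidation (ene reaction, then [2,3]-sigmatropic shift) hydroxylates the E-methyl group of a trisubstituted alkene selectively, and the vinyl group has no allylic hydrogen.

Step 3
Reactants: 3 (2E,6R)-6-(tert-butyldimethylsilyloxy)-2,6-dimethylocta-2,7-dien-1-ol
Product: 5 (3R,6E)-3-(tert-butyldimethylsilyloxy)-8-chloro-3,7-dimethylocta-1,6-diene, via allylic mesylate 4 (not isolated)
Conditions: MsCl, 2,4,6-collidine, LiCl, DMF, 0 °C
Reagents that add atoms: lithium chloride, [Li+].[Cl-]
Why: In the Collington–Meyers chlorination the mesylate formed in the flask is displaced by chloride in an SN2 reaction at the primary carbon, so neither allylic transposition nor loss of the E geometry is expected.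

Step 4
Reactants: 5 (3R,6E)-3-(tert-butyldimethylsilyloxy)-8-chloro-3,7-dimethylocta-1,6-diene; 6 β-cyclocitral (2,6,6-trimethylcyclohex-1-ene-1-carbaldehyde)
Product: 8 (8E,13R)-13-O-TBS-9,10-seco-labda-5(10),8,14-triene-6,13-diol as a mixture of C6 epimers, via allylbarium chloride 7 (not isolated)
Conditions: BaI2, LiC12H10 (lithium biphenylide), THF, rt (activated zerovalent barium); 5, −78 °C; then 6, −78 °C
Reagents that add atoms: none
Why: Allylbarium reagents (Yamamoto allylation) add to aldehydes through their α-carbon with retention of the E geometry, whereas Mg, Zn or In Barbier reagents would give the branched γ-adduct; only 1,2-addition is possible because C10 is fully substituted, and the C6 configuration is irrelevant because step 5 erases it.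

Step 5
Reactants: 8 (8E,13R)-13-O-TBS-9,10-seco-labda-5(10),8,14-triene-6,13-diol (C6 epimers)
Product: 9 (13R)-13-O-TBS-labda-5,14-diene-8α,13-diol (9α-H, 10β-methyl)
Conditions: (S,S)-IDPi acid HN[P(=NSO2CF3)(O2C20H10Ar2)]2, Ar = 3,5-(CF3)2C6H3 (5 mol %), H2O (3 equiv), (CF3)2CHOH/CH2Cl2 (1:4), −40 °C
Reagents that add atoms: water, O
Why: Proposed new method: the acid ionises the C6 carbinol, both epimers giving the same C6–C5–C10 allyl cation held as an ion pair in the pocket of the chiral imidodiphosphorimidate anion; C9 of the (8E)-alkene then bonds to C10 and the developing C8 cation is taken by water, so the step is a net isomerisation of 8. The closest known reaction types are acid-promoted cyclisations of β-cyclogeranyl carbinols onto tethered arenes, Johnson allylic-alcohol-initiated cation–olefin cyclisations and confined-acid-catalysed polyene cyclisations in fluorinated alcohols; an alkene nucleophile, water capture and counteranion control have not been combined on this cation. Ring B closes 6-endo with respect to the C8=C9 alkene (the five-membered alternative needs a secondary C9 cation, attack at C6 a four-membered ring) and C5=C6 is left behind. C8 and C9 are set by the E-alkene and anti addition (C10 and water on opposite faces: equatorial 8α-OH, axial C17, axial 9α-H, equatorial C11); C9 relative to C10 by the chair-like arrangement in which the C11 chain points away from ring A, which itself forces the C6–C7 tether onto the C20 side of C10; the absolute face of planar C10, for which C13 is too remote, by the chiral counteranion. The step needs ionisation at C6 and not at the tertiary allylic C13 ether, which the far better stabilised trialkyl allyl cation and the weakly basic, bulky silyl ether should secure; it also needs water capture in preference to loss of H7 or closure of an 8,13-oxide, which low temperature, added water and the silyl group on O13 should favour.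

Step 6
Reactants: 9 (13R)-13-O-TBS-labda-5,14-diene-8α,13-diol
Product: 10 (13R)-13-O-TBS-5α,6α-epoxylabd-14-ene-8α,13-diol
Conditions: mCPBA (1.1 equiv), CH2Cl2/aq. phosphate buffer (pH 8), 0 °C
Reagents that add atoms: 3-chloroperoxybenzoic acid, OOC(=O)c1cccc(Cl)c1
Why: In this Prilezhaev epoxidation the trisubstituted Δ5 bond should react far faster than the monosubstituted, oxygen-deactivated vinyl group, and the peracid should come from the α face because the β face is screened by the 10β-, 4β- and 8β-methyl groups while the homoallylic 8α-OH can guide it.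

Step 7
Reactants: 10 (13R)-13-O-TBS-5α,6α-epoxylabd-14-ene-8α,13-diol
Product: 11 (13R)-13-O-TBS-labd-14-ene-6α,8α,13-triol (5α-H)
Conditions: Cp2TiCl2 (2.5 equiv), Mn dust, THF, rt; then 10, H2O (10 equiv), rt
Reagents that add atoms: none
Why: In the Nugent–RajanBabu reductive epoxide opening, Cp2TiCl (trivalent titanium) cleaves the C5–O bond to the tertiary C5 radical without the cationic methyl shifts that threaten at C4 and C10; the C6–O bond is not broken, so 6α is kept, and hydrogen-atom transfer from the aqua complex of Cp2TiCl should reach C5 on the α face, anti to the flanking 10β- and 4β-methyl groups, to give the trans-decalin.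

Step 8
Reactants: 11 (13R)-13-O-TBS-labd-14-ene-6α,8α,13-triol; 12 angelic acid ((Z)-2-methylbut-2-enoic acid)
Product: 14 (13R)-6α-angeloyloxy-13-O-TBS-labd-14-ene-8α,13-diol, via mixed anhydride 13 (not isolated)
Conditions: 12, 2,4,6-Cl3C6H2COCl, Et3N, toluene, rt; then 11, 80 °C
Reagents that add atoms: none
Why: Yamaguchi-type esterification through the 2,4,6-trichlorobenzoic mixed anhydride without DMAP is the established way to make angelates without Z-to-E isomerisation, and only the secondary equatorial 6α-OH should react because the 8α-OH is tertiary and O13 is silylated.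

Step 9
Reactants: 14 (13R)-6α-angeloyloxy-13-O-TBS-labd-14-ene-8α,13-diol
Product: 15 (13R)-6α-angeloyloxylabd-14-ene-8α,13-diol (target)
Conditions: Bu4NF, AcOH, THF, 45 °C
Reagents that add atoms: none
Why: Fluoride-mediated desilylation of the tertiary silyl ether, buffered with acetic acid so that the angelate should neither isomerise nor migrate, touches no stereocentre.

## Compound list

1 | (R)-linalool, (3R)-3,7-dimethylocta-1,6-dien-3-ol | C=C[C@](C)(O)CCC=C(C)C | starting material
2 | (R)-linalool tert-butyldimethylsilyl ether | C=C[C@](C)(O[Si](C)(C)C(C)(C)C)CCC=C(C)C | intermediate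
3 | (2E,6R)-6-(tert-butyldimethylsilyloxy)-2,6-dimethylocta-2,7-dien-1-ol | C=C[C@](C)(O[Si](C)(C)C(C)(C)C)CC/C=C(\C)CO | intermediate
4 | methanesulfonate of 3 (not isolated) | C=C[C@](C)(O[Si](C)(C)C(C)(C)C)CC/C=C(\C)COS(C)(=O)=O | intermediate
5 | (3R,6E)-3-(tert-butyldimethylsilyloxy)-8-chloro-3,7-dimethylocta-1,6-diene | C=C[C@](C)(O[Si](C)(C)C(C)(C)C)CC/C=C(\C)CCl | intermediate
6 | β-cyclocitral, 2,6,6-trimethylcyclohex-1-ene-1-carbaldehyde | CC1=C(C=O)C(C)(C)CCC1 | starting material
7 | allylbarium chloride from 5, barium on the former CH2Cl carbon (not isolated) | C=C[C@](C)(O[Si](C)(C)C(C)(C)C)CC/C=C(\C)C[Ba]Cl | intermediate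
8 | (8E,13R)-13-O-TBS-9,10-seco-labda-5(10),8,14-triene-6,13-diol, C6 epimers; (3E,7R)-7-(tert-butyldimethylsilyloxy)-3,7-dimethyl-1-(2,6,6-trimethylcyclohex-1-en-1-yl)nona-3,8-dien-1-ol | C=C[C@](C)(O[Si](C)(C)C(C)(C)C)CC/C=C(\C)CC(O)C1=C(C)CCCC1(C)C | intermediate
9 | (13R)-13-O-TBS-labda-5,14-diene-8α,13-diol (9α-H, 10β-methyl) | C=C[C@](C)(O[Si](C)(C)C(C)(C)C)CC[C@@H]1[C@@]2(C)CCCC(C)(C)C2=CC[C@@]1(C)O | intermediate
10 | (13R)-13-O-TBS-5α,6α-epoxylabd-14-ene-8α,13-diol | C=C[C@](C)(O[Si](C)(C)C(C)(C)C)CC[C@@H]1[C@@]2(C)CCCC(C)(C)[C@@]23O[C@H]3C[C@@]1(C)O | intermediate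
11 | (13R)-13-O-TBS-labd-14-ene-6α,8α,13-triol (5α-H) | C=C[C@](C)(O[Si](C)(C)C(C)(C)C)CC[C@@H]1[C@@]2(C)CCCC(C)(C)[C@@H]2[C@@H](O)C[C@@]1(C)O | intermediate
12 | angelic acid, (Z)-2-methylbut-2-enoic acid | C/C=C(/C)C(=O)O | starting material
13 | angelic 2,4,6-trichlorobenzoic anhydride (not isolated) | C/C=C(/C)C(=O)OC(=O)c1c(Cl)cc(Cl)cc1Cl | intermediate
14 | (13R)-6α-angeloyloxy-13-O-TBS-labd-14-ene-8α,13-diol | C=C[C@](C)(O[Si](C)(C)C(C)(C)C)CC[C@@H]1[C@@]2(C)CCCC(C)(C)[C@@H]2[C@@H](OC(=O)/C(C)=C\C)C[C@@]1(C)O | intermediate
15 | (13R)-6α-angeloyloxylabd-14-ene-8α,13-diol, (5S,6S,8R,9R,10S,13R) | C=C[C@](C)(O)CC[C@@H]1[C@@]2(C)CCCC(C)(C)[C@@H]2[C@@H](OC(=O)/C(C)=C\C)C[C@@]1(C)O | target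

## Step count and risks

Total step count: 9. Longest linear sequence: 9 steps (1 to 15).

**Step 5 (proposed new method).** What may go wrong: the counteranion may fail to discriminate the two faces of planar C10, and the C8 cation may lose a proton (towards the conjugated 5,7-diene) or be trapped by O13 instead of by water.
Fallback, from 8 back to 9: reagent control would be given up and the C13 centre used as a resolving handle. Compound 8 would be cyclised with the achiral protic acid CF3CO2H (5 equiv) in CH2Cl2 at −78 °C, the Johnson-type allylic-alcohol-initiated cation–olefin cyclisation in which the tertiary cation is trapped as its trifluoroacetate. This should give the 8-O-trifluoroacetate of 9 F1 together with the ring-diastereomeric trifluoroacetate F2. K2CO3 in aqueous MeOH would cleave both esters to 9 and the ring diastereomer of 9 (8β-OH, 9β-H, 10α-methyl, 13R) F3. Because C13 makes these two diastereomers, they would be separated by chromatography, and 9 would re-enter the route at step 6.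

**Step 7.** What may go wrong: hydrogen-atom delivery to the C5 radical may be unselective (cis-fused by-product), or the titanium-bound radical may lose oxygen and return the alkene.
Fallback, from 10 back to 11: the opening would be run as in step 7, and the crude mixture of 11 and its 5β-epimer F4 would be oxidised with Dess–Martin periodinane in CH2Cl2 to the 8α-hydroxy-6-ketones, the 5β-ketone F5 and the 5α-ketone F6. NaOMe in MeOH at 0 °C would equilibrate F5 into the trans-fused F6 through the C5 enolate. Reduction of F6 with Li in liquid NH3/THF at −78 °C, which gives the thermodynamically preferred equatorial alcohol, would return 11.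

**Step 8.** What may go wrong: acylation of the hindered 6α-hydroxyl next to the C4 methyl groups may be slow, and prolonged heating may isomerise the angeloyl group to the tigloyl group.
Fallback, from 11 back to 14: the Z-enoate would be built on the molecule instead of being transferred. Compound 11 would be esterified with 2-[bis(2,2,2-trifluoroethoxy)phosphoryl]propanoic acid (DCC, DMAP, CH2Cl2) to the 6α-phosphonopropionate F7. Still–Gennari olefination of F7 with acetaldehyde (KN(SiMe3)2, 18-crown-6, THF, −78 °C) should then give the Z-trisubstituted ester, which is 14.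

## Further compounds

F1 | step 5 | 8-O-trifluoroacetate of 9 | C=C[C@](C)(O[Si](C)(C)C(C)(C)C)CC[C@@H]1[C@@]2(C)CCCC(C)(C)C2=CC[C@@]1(C)OC(=O)C(F)(F)F
F2 | step 5 | ring-diastereomeric 8-O-trifluoroacetate (8β-O, 9β-H, 10α-methyl, 13R) | C=C[C@](C)(O[Si](C)(C)C(C)(C)C)CC[C@H]1[C@]2(C)CCCC(C)(C)C2=CC[C@]1(C)OC(=O)C(F)(F)F
F3 | step 5 | ring diastereomer of 9 (8β-OH, 9β-H, 10α-methyl, 13R) | C=C[C@](C)(O[Si](C)(C)C(C)(C)C)CC[C@H]1[C@]2(C)CCCC(C)(C)C2=CC[C@]1(C)O
F4 | step 7 | 5β-epimer of 11 | C=C[C@](C)(O[Si](C)(C)C(C)(C)C)CC[C@@H]1[C@@]2(C)CCCC(C)(C)[C@H]2[C@@H](O)C[C@@]1(C)O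
F5 | step 7 | (13R)-13-O-TBS-8α,13-dihydroxy-5β-labd-14-en-6-one | C=C[C@](C)(O[Si](C)(C)C(C)(C)C)CC[C@@H]1[C@@]2(C)CCCC(C)(C)[C@H]2C(=O)C[C@@]1(C)O
F6 | step 7 | (13R)-13-O-TBS-8α,13-dihydroxy-5α-labd-14-en-6-one | C=C[C@](C)(O[Si](C)(C)C(C)(C)C)CC[C@@H]1[C@@]2(C)CCCC(C)(C)[C@@H]2C(=O)C[C@@]1(C)O
F7 | step 8 | 6α-{2-[bis(2,2,2-trifluoroethoxy)phosphoryl]propanoyloxy} derivative of 11 | C=C[C@](C)(O[Si](C)(C)C(C)(C)C)CC[C@@H]1[C@@]2(C)CCCC(C)(C)[C@@H]2[C@@H](OC(=O)C(C)P(=O)(OCC(F)(F)F)OCC(F)(F)F)C[C@@]1(C)O
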